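**Plan**

- Retrosynthesis: the pyridone ring N1–C2(Me)–C3(OMe)–C4(=O)–C4a–C8a is a masked 3-hydroxypyridine. It is cut at N1–C8a and traced back to a 2-(1-aminoethyl)-3-benzyloxyfuran: the amine carbon becomes C2, furan C2/C3/C3a/C7a become C3/C4/C4a/C8a, the furan ring oxygen becomes the C3 oxygen and the benzyloxy oxygen the C4 oxygen. This oxygen pattern is what allows an oxidative furan-to-pyridine ring expansion.
- Further cuts: the C–C bond between furan C2 and its two-carbon side chain (aldol), the furanone O1–C2 and C3–C3a bonds (chloroacetyl unit), and the C5–C1' bond to the 5-phenylpentyl chain (conjugate addition).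
- Forward: the cyclohexane ring is present from the start; the furanone ring is annulated onto the regiodefined enol ether left by the conjugate addition; the pyridine ring is formed last, from the furan, in the key step. O-Methylation, debenzylation to the pyridone and desilylation finish the route.
- Stereochemistry: C8 comes from (1R,2R)-cyclohexane-1,2-diol; C5 is set by the ligand-controlled copper-catalysed conjugate addition of the Grignard reagent; the amine carbon is left uncontrolled because it becomes the aromatic C2.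

Key step: step 11

Assumption: in step 5 the chiral ferrocenyl diphosphine, not the remote silyloxy group at C6 of the enone, is taken to decide the face of attack at the β-carbon; the ligand enantiomer is chosen by its sense of induction on cyclohex-2-en-1-one (the one giving (S)-3-alkylcyclohexanones).
Abbreviations: TBS = tert-butyldimethylsilyl, Bn = benzyl.

**Route**

Step 1
Reactants: 1 (1R,2R)-cyclohexane-1,2-diol
Product: 2 (1R,2R)-2-(TBS-oxy)cyclohexan-1-ol
Conditions: TBSCl (1.0 equiv), imidazole, DMF, 0 °C to rt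
Reagents that add atoms: tert-butyldimethylsilyl chloride, CC(C)(C)[Si](C)(C)Cl
Why: Silyl ether formation on a C2-symmetric trans-diol should stop at the mono-ether because the first silyl group shields the neighbouring hydroxyl, and no stereocentre is touched.

Step 2
Reactants: 2 (1R,2R)-2-(TBS-oxy)cyclohexan-1-ol
Product: 3 (2R)-2-(TBS-oxy)cyclohexan-1-one
Conditions: (n-Pr)4N[RuO4] (5 mol %), N-methylmorpholine N-oxide, 4 Å molecular sieves, CH2Cl2, rt
Reagents that add atoms: none
Why: Ley–Griffith oxidation of the secondary alcohol under neutral conditions should give the α-silyloxy ketone without epimerising its stereocentre.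

Step 3
Reactants: 3 (2R)-2-(TBS-oxy)cyclohexan-1-one
Product: 6 (6R)-6-(TBS-oxy)cyclohex-2-en-1-one, via lithium enolate 4 (not isolated), via silyl enol ether 5 (not isolated)
Conditions: LiN(iPr)2, THF, −78 °C; Me3SiCl; solvent exchange; Pd(OAc)2 (1.05 equiv), MeCN, rt
Reagents that add atoms: none
Why: Kinetic deprotonation of an α-silyloxy ketone occurs at the methylene carbon remote from the silyloxy group, and Saegusa–Ito oxidation of the derived silyl enol ether gives the enone while the never-enolised C6 stereocentre is retained.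

Step 4
Reactants: 7 (5-bromopentyl)benzene
Product: 8 (5-phenylpentyl)magnesium bromide
Conditions: Mg turnings, I2 (cat.), Et2O, reflux; titrated ethereal solution used directly
Reagents that add atoms: magnesium, [Mg]
Why: Grignard reagent formation by insertion of magnesium into the primary alkyl bromide gives the nucleophile as the ethereal solution that the copper-catalysed addition of step 5 requires.

Step 5
Reactants: 6 (6R)-6-(TBS-oxy)cyclohex-2-en-1-one; 8 (5-phenylpentyl)magnesium bromide
Product: 10 tert-butyldimethyl{[(1R,4S)-4-(5-phenylpentyl)-2-(trimethylsilyloxy)cyclohex-2-en-1-yl]oxy}silane, via magnesium enolate 9 (not isolated)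
Conditions: CuCl (5 mol %), 1-(diphenylphosphino)-2-[α-(dimethylamino)-2-(diphenylphosphino)benzyl]ferrocene (TaniaPhos, 6 mol %, the enantiomer that takes cyclohex-2-en-1-one to (S)-3-alkylcyclohexanones), Et2O, −40 °C, slow addition of 8 (1.15 equiv); then Me3SiCl, Et3N, DMPU, −40 °C to rt; pentane, filtration through basic alumina
Reagents that add atoms: chlorotrimethylsilane, C[Si](C)(C)Cl
Why: Copper-catalysed enantioselective conjugate addition of a Grignard reagent to a cyclohexenone under ferrocenyl diphosphine control, with O-silylation of the magnesium enolate, in which the chosen ligand enantiomer should set the chain-bearing carbon as S and cis to the silyloxy group, while the trapping locks the enol double bond towards that carbon.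

Step 6
Reactants: 10 tert-butyldimethyl{[(1R,4S)-4-(5-phenylpentyl)-2-(trimethylsilyloxy)cyclohex-2-en-1-yl]oxy}silane; 11 chloroacetyl chloride
Product: 13 (4S,7R)-7-(TBS-oxy)-4-(5-phenylpentyl)-4,5,6,7-tetrahydro-1-benzofuran-3(2H)-one, via chloroacetyl diketone 12 (not isolated)
Conditions: ZnCl2 (1.0 equiv), CH2Cl2/Et2O, 0 °C to rt; then Et3N, rt
Reagents that add atoms: none
Why: Zinc chloride-promoted C-acylation of a silyl enol ether by an acid chloride (Mukaiyama-type acylation) places the chloroacetyl group on the carbon fixed by the enol ether, and triethylamine then closes the furan-3(2H)-one by 5-exo-tet O-alkylation of the ring enolate oxygen, leaving C4 and C7 untouched.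

Step 7
Reactants: 13 (4S,7R)-7-(TBS-oxy)-4-(5-phenylpentyl)-4,5,6,7-tetrahydro-1-benzofuran-3(2H)-one; 14 acetaldehyde
Product: 16 (4S,7R)-7-(TBS-oxy)-2-(1-hydroxyethyl)-4-(5-phenylpentyl)-4,5,6,7-tetrahydro-1-benzofuran-3(2H)-one (diastereomer mixture at C2 and the carbinol carbon), via lithium furan-3-olate 15 (not isolated)
Conditions: LiN(iPr)2, THF, −78 °C; MeCHO, −78 °C; AcOH quench at −78 °C
Reagents that add atoms: none
Why: Aldol addition at C2, the most acidic site of a furan-3(2H)-one because deprotonation gives an aromatic furan-3-olate that reacts with aldehydes through carbon; the two new stereocentres are uncontrolled and both disappear in step 8.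

Step 8
Reactants: 16 (4S,7R)-7-(TBS-oxy)-2-(1-hydroxyethyl)-4-(5-phenylpentyl)-4,5,6,7-tetrahydro-1-benzofuran-3(2H)-one
Product: 17 1-[(4S,7R)-7-(TBS-oxy)-3-hydroxy-4-(5-phenylpentyl)-4,5,6,7-tetrahydro-1-benzofuran-2-yl]ethan-1-one
Conditions: Dess–Martin periodinane (1.2 equiv), NaHCO3, CH2Cl2, 0 °C to rt
Reagents that add atoms: none
Why: Dess–Martin oxidation of the β-hydroxy ketone gives the 2-acetylfuran-3(2H)-one, which should tautomerise to the hydrogen-bonded aromatic 2-acetyl-3-hydroxyfuran.

Step 9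
Reactants: 17 1-[(4S,7R)-7-(TBS-oxy)-3-hydroxy-4-(5-phenylpentyl)-4,5,6,7-tetrahydro-1-benzofuran-2-yl]ethan-1-one
Product: 18 1-[(4S,7R)-3-(benzyloxy)-7-(TBS-oxy)-4-(5-phenylpentyl)-4,5,6,7-tetrahydro-1-benzofuran-2-yl]ethan-1-one
Conditions: BnBr, K2CO3, DMF, rt to 50 °C
Reagents that add atoms: benzyl bromide, BrCc1ccccc1
Why: Williamson ether synthesis on the acidic chelated hydroxyl of a 2-acyl-3-hydroxyfuran (the analogue of an ortho-hydroxyaryl ketone) should give the O-benzyl ether, since C-alkylation would cost the furan its aromaticity.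

Step 10
Reactants: 18 1-[(4S,7R)-3-(benzyloxy)-7-(TBS-oxy)-4-(5-phenylpentyl)-4,5,6,7-tetrahydro-1-benzofuran-2-yl]ethan-1-one
Product: 20 1-[(4S,7R)-3-(benzyloxy)-7-(TBS-oxy)-4-(5-phenylpentyl)-4,5,6,7-tetrahydro-1-benzofuran-2-yl]ethan-1-amine (both epimers at the amine carbon), via ketimine 19 (not isolated)
Conditions: NH3 (2 M in EtOH), Ti(OiPr)4, rt; then NaBH4, 0 °C to rt; aqueous NH3 work-up; used without storage
Reagents that add atoms: ammonia, N
Why: Reductive amination of an aryl methyl ketone, with Ti(OiPr)4 driving ketimine formation and NaBH4 reducing the imine to the primary amine, whose new stereocentre is left uncontrolled because this carbon becomes the sp2 C2 of the pyridine in step 11.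

Step 11
Reactants: 20 1-[(4S,7R)-3-(benzyloxy)-7-(TBS-oxy)-4-(5-phenylpentyl)-4,5,6,7-tetrahydro-1-benzofuran-2-yl]ethan-1-amine
Product: 24 (5S,8R)-4-(benzyloxy)-8-(TBS-oxy)-2-methyl-5-(5-phenylpentyl)-5,6,7,8-tetrahydroquinolin-3-ol, via bromo hemiketal 21 (not isolated), via cis-ene-dione 22 (not isolated), via 2H-pyridin-3-one 23 (not isolated)
Conditions: AcOH (1.1 equiv), NaOAc (2.5 equiv), THF/H2O (4:1), 0 °C; NBS (1.05 equiv), 0 °C, then rt; NaHCO3 work-up
Reagents that add atoms: none
Why: NBS transfers Br+ to C2 of the protonated furfurylamine (the enol-ether carbon next to the benzyloxy group), water adds to C7a across the 2,5-positions to give bromo hemiketal 21, and this fragments with loss of bromide to cis-ene-dione 22, in which the furan oxygen has become the ketone oxygen on the former C2. As the buffer frees the α-amino ketone nitrogen, it adds to the C7a ketone in a 6-exo-trig closure that forms N1–C8a and the six-membered ring; loss of water gives 2H-pyridin-3-one 23, and enolisation of its C2–H aromatises the ring to the 3-hydroxypyridine. The closest known reaction type is the aza-Achmatowicz oxidation in the form used for free furfurylamines, the oxidative ring expansion of 2-(aminoalkyl)furans to 3-pyridinols. No stereocentre is formed: the amine carbon ends as the sp2 C2, while C5 and C8 are carried over from C4 and C7 of the furan. The step needs 2,5- instead of 2,3-addition to the 3-benzyloxyfuran, attack of bromine on carbon and not on nitrogen, and no enolisation at C7 next to the transient ketone. These should be secured by the bromine at C2, which makes the ring oxygen the weaker donor so that water attacks C7a and the adduct fragments irreversibly, by protonation of the amine at pH 5, and by the fast intramolecular condensation at 0 °C.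

Step 12
Reactants: 24 (5S,8R)-4-(benzyloxy)-8-(TBS-oxy)-2-methyl-5-(5-phenylpentyl)-5,6,7,8-tetrahydroquinolin-3-ol
Product: 25 (5S,8R)-4-(benzyloxy)-8-(TBS-oxy)-3-methoxy-2-methyl-5-(5-phenylpentyl)-5,6,7,8-tetrahydroquinoline
Conditions: MeI, Cs2CO3, DMF, 0 °C to rt
Reagents that add atoms: iodomethane, CI
Why: Williamson O-methylation of the 3-pyridinol, done while the C4 oxygen is still benzylated so that only one hydroxyl is free, with N-methylation expected to be slow because the ring nitrogen lies between the C2 methyl group and C8 with its bulky silyloxy substituent.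

Step 13
Reactants: 25 (5S,8R)-4-(benzyloxy)-8-(TBS-oxy)-3-methoxy-2-methyl-5-(5-phenylpentyl)-5,6,7,8-tetrahydroquinoline
Product: 26 (5S,8R)-8-(TBS-oxy)-3-methoxy-2-methyl-5-(5-phenylpentyl)-5,6,7,8-tetrahydroquinolin-4(1H)-one
Conditions: H2 (1 atm), Pd/C (10 %), EtOAc/EtOH, rt
Reagents that add atoms: none
Why: Catalytic hydrogenolysis of the benzyl ether gives the pyridin-4-ol, which rests as the 4(1H)-pyridone tautomer, while the secondary silyl ether and the side-chain phenyl ring should survive one atmosphere of hydrogen at room temperature.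

Step 14
Reactants: 26 (5S,8R)-8-(TBS-oxy)-3-methoxy-2-methyl-5-(5-phenylpentyl)-5,6,7,8-tetrahydroquinolin-4(1H)-one
Product: 27 (5S,8R)-8-hydroxy-3-methoxy-2-methyl-5-(5-phenylpentyl)-5,6,7,8-tetrahydroquinolin-4(1H)-one (target)
Conditions: HF·pyridine, THF/pyridine, 0 °C to rt
Reagents that add atoms: none
Why: Fluoride-mediated desilylation of the secondary silyl ether under buffered conditions should free the C8 alcohol without ionising this position, so the 8R configuration is retained.

**Compound list**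

1 | (1R,2R)-cyclohexane-1,2-diol | O[C@@H]1CCCC[C@H]1O | starting material
2 | (1R,2R)-2-[(tert-butyldimethylsilyl)oxy]cyclohexan-1-ol | O[C@@H]1CCCC[C@H]1O[Si](C)(C)C(C)(C)C | intermediate
3 | (2R)-2-[(tert-butyldimethylsilyl)oxy]cyclohexan-1-one | O=C1CCCC[C@H]1O[Si](C)(C)C(C)(C)C | intermediate
4 | lithium (6R)-6-[(tert-butyldimethylsilyl)oxy]cyclohex-1-en-1-olate | [Li]OC1=CCCC[C@H]1O[Si](C)(C)C(C)(C)C | intermediate (not isolated)
5 | tert-butyldimethyl{[(1R)-2-(trimethylsilyloxy)cyclohex-2-en-1-yl]oxy}silane | C[Si](C)(C)OC1=CCCC[C@H]1O[Si](C)(C)C(C)(C)C | intermediate (not isolated)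
6 | (6R)-6-[(tert-butyldimethylsilyl)oxy]cyclohex-2-en-1-one | O=C1C=CCC[C@H]1O[Si](C)(C)C(C)(C)C | intermediate
7 | (5-bromopentyl)benzene | BrCCCCCc1ccccc1 | starting material
8 | (5-phenylpentyl)magnesium bromide | Br[Mg]CCCCCc1ccccc1 | intermediate
9 | bromomagnesium (3S,6R)-6-[(tert-butyldimethylsilyl)oxy]-3-(5-phenylpentyl)cyclohex-1-en-1-olate | Br[Mg]OC1=C[C@@H](CCCCCc2ccccc2)CC[C@H]1O[Si](C)(C)C(C)(C)C | intermediate (not isolated)
10 | tert-butyldimethyl{[(1R,4S)-4-(5-phenylpentyl)-2-(trimethylsilyloxy)cyclohex-2-en-1-yl]oxy}silane | C[Si](C)(C)OC1=C[C@@H](CCCCCc2ccccc2)CC[C@H]1O[Si](C)(C)C(C)(C)C | intermediate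
11 | chloroacetyl chloride | ClCC(Cl)=O | starting material
12 | (3S,6R)-6-[(tert-butyldimethylsilyl)oxy]-2-(chloroacetyl)-3-(5-phenylpentyl)cyclohexan-1-one (C2 epimers and enol forms) | O=C1C(C(=O)CCl)[C@@H](CCCCCc2ccccc2)CC[C@H]1O[Si](C)(C)C(C)(C)C | intermediate (not isolated)
13 | (4S,7R)-7-[(tert-butyldimethylsilyl)oxy]-4-(5-phenylpentyl)-4,5,6,7-tetrahydro-1-benzofuran-3(2H)-one | O=C1COC2=C1[C@@H](CCCCCc1ccccc1)CC[C@H]2O[Si](C)(C)C(C)(C)C | intermediate
14 | acetaldehyde | CC=O | starting material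
15 | lithium (4S,7R)-7-[(tert-butyldimethylsilyl)oxy]-4-(5-phenylpentyl)-4,5,6,7-tetrahydro-1-benzofuran-3-olate | [Li]Oc1coc2c1[C@@H](CCCCCc1ccccc1)CC[C@H]2O[Si](C)(C)C(C)(C)C | intermediate (not isolated)
16 | (4S,7R)-7-[(tert-butyldimethylsilyl)oxy]-2-(1-hydroxyethyl)-4-(5-phenylpentyl)-4,5,6,7-tetrahydro-1-benzofuran-3(2H)-one (mixture at C2 and the carbinol carbon) | CC(O)C1OC2=C(C1=O)[C@@H](CCCCCc1ccccc1)CC[C@H]2O[Si](C)(C)C(C)(C)C | intermediate
17 | 1-[(4S,7R)-7-[(tert-butyldimethylsilyl)oxy]-3-hydroxy-4-(5-phenylpentyl)-4,5,6,7-tetrahydro-1-benzofuran-2-yl]ethan-1-one | CC(=O)c1oc2c(c1O)[C@@H](CCCCCc1ccccc1)CC[C@H]2O[Si](C)(C)C(C)(C)C | intermediate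
18 | 1-[(4S,7R)-3-(benzyloxy)-7-[(tert-butyldimethylsilyl)oxy]-4-(5-phenylpentyl)-4,5,6,7-tetrahydro-1-benzofuran-2-yl]ethan-1-one | CC(=O)c1oc2c(c1OCc1ccccc1)[C@@H](CCCCCc1ccccc1)CC[C@H]2O[Si](C)(C)C(C)(C)C | intermediate
19 | 1-[(4S,7R)-3-(benzyloxy)-7-[(tert-butyldimethylsilyl)oxy]-4-(5-phenylpentyl)-4,5,6,7-tetrahydro-1-benzofuran-2-yl]ethan-1-imine | CC(=N)c1oc2c(c1OCc1ccccc1)[C@@H](CCCCCc1ccccc1)CC[C@H]2O[Si](C)(C)C(C)(C)C | intermediate (not isolated)
20 | 1-[(4S,7R)-3-(benzyloxy)-7-[(tert-butyldimethylsilyl)oxy]-4-(5-phenylpentyl)-4,5,6,7-tetrahydro-1-benzofuran-2-yl]ethan-1-amine (both epimers at the amine carbon) | CC(N)c1oc2c(c1OCc1ccccc1)[C@@H](CCCCCc1ccccc1)CC[C@H]2O[Si](C)(C)C(C)(C)C | intermediate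
21 | 1-[(4S,7R)-3-(benzyloxy)-2-bromo-7-[(tert-butyldimethylsilyl)oxy]-7a-hydroxy-4-(5-phenylpentyl)-2,4,5,6,7,7a-hexahydro-1-benzofuran-2-yl]ethan-1-amine (C2 and C7a undefined) | CC(N)C1(Br)OC2(O)C(=C1OCc1ccccc1)[C@@H](CCCCCc1ccccc1)CC[C@H]2O[Si](C)(C)C(C)(C)C | intermediate (not isolated)
22 | (2E,3S,6R)-2-[3-amino-1-(benzyloxy)-2-oxobutylidene]-6-[(tert-butyldimethylsilyl)oxy]-3-(5-phenylpentyl)cyclohexan-1-one (the two carbonyl groups cis on the double bond) | O=C1/C(=C(/OCc2ccccc2)C(=O)C(C)N)[C@@H](CCCCCc2ccccc2)CC[C@H]1O[Si](C)(C)C(C)(C)C | intermediate (not isolated)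
23 | (5S,8R)-4-(benzyloxy)-8-[(tert-butyldimethylsilyl)oxy]-2-methyl-5-(5-phenylpentyl)-5,6,7,8-tetrahydroquinolin-3(2H)-one (C2 undefined) | CC1N=C2C(=C(OCc3ccccc3)C1=O)[C@@H](CCCCCc3ccccc3)CC[C@H]2O[Si](C)(C)C(C)(C)C | intermediate (not isolated)
24 | (5S,8R)-4-(benzyloxy)-8-[(tert-butyldimethylsilyl)oxy]-2-methyl-5-(5-phenylpentyl)-5,6,7,8-tetrahydroquinolin-3-ol | Oc1c(C)nc2c(c1OCc1ccccc1)[C@@H](CCCCCc1ccccc1)CC[C@H]2O[Si](C)(C)C(C)(C)C | intermediate
25 | (5S,8R)-4-(benzyloxy)-8-[(tert-butyldimethylsilyl)oxy]-3-methoxy-2-methyl-5-(5-phenylpentyl)-5,6,7,8-tetrahydroquinoline | COc1c(C)nc2c(c1OCc1ccccc1)[C@@H](CCCCCc1ccccc1)CC[C@H]2O[Si](C)(C)C(C)(C)C | intermediate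
26 | (5S,8R)-8-[(tert-butyldimethylsilyl)oxy]-3-methoxy-2-methyl-5-(5-phenylpentyl)-5,6,7,8-tetrahydroquinolin-4(1H)-one | COc1c(C)[nH]c2c(c1=O)[C@@H](CCCCCc1ccccc1)CC[C@H]2O[Si](C)(C)C(C)(C)C | intermediate
27 | (5S,8R)-8-hydroxy-3-methoxy-2-methyl-5-(5-phenylpentyl)-5,6,7,8-tetrahydroquinolin-4(1H)-one | COc1c(C)[nH]c2c(c1=O)[C@@H](CCCCCc1ccccc1)CC[C@H]2O | target

**Step count**

Total: 14 steps. Longest linear sequence: 13 steps (steps 1–3 and 5–14); step 4 is a one-step side branch.

**Steps most likely to fail**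

Step 5. The resident C6 stereocentre may oppose the ligand (mismatched pairing), so that facial selectivity at the β-carbon falls. Uncatalysed 1,2-addition of the Grignard reagent to the carbonyl group may also compete if the α'-silyloxy group slows the copper-catalysed pathway.
Fallback (sets out from 8, returns at 10): the chain is introduced first on the unsubstituted enone, where the ligand meets no resident stereocentre. Commercial cyclohex-2-en-1-one and 8 under the same CuCl/ferrocenyl diphosphine catalyst, with a 1 M HCl quench, should give (3S)-3-(5-phenylpentyl)cyclohexan-1-one F1. L-Proline-catalysed α-aminoxylation with nitrosobenzene at the less hindered C6 methylene should then give (2R,5S)-2-[(phenylamino)oxy]-5-(5-phenylpentyl)cyclohexan-1-one F2, with the new centre set by the catalyst. Hydrogenolysis of the N–O bond (H2, Pd/C, EtOAc) should give the ketol (2R,5S)-2-hydroxy-5-(5-phenylpentyl)cyclohexan-1-one F3, and silylation (TBSCl, imidazole) should give (2R,5S)-2-[(tert-butyldimethylsilyl)oxy]-5-(5-phenylpentyl)cyclohexan-1-one F4. Kinetic enolisation away from the silyloxy carbon with internal silyl quench (LiN(iPr)2 added to F4 and Me3SiCl, THF, −78 °C) returns to 10.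

Step 11. Water may add to C3 instead of C7a, with loss of the benzyl group; bromine may be taken up by nitrogen; or the open ene-dione may enolise towards C7 before the amine captures it, eroding the C8 configuration.
Fallback (sets out from 20, returns at 24): the nitrogen is masked as a carbamate and the furan is oxidised by cycloaddition instead of halogenation. Allyl chloroformate and NaHCO3 should convert 20 to allyl N-{1-[(4S,7R)-3-(benzyloxy)-7-[(tert-butyldimethylsilyl)oxy]-4-(5-phenylpentyl)-4,5,6,7-tetrahydro-1-benzofuran-2-yl]ethyl}carbamate F5. Photooxygenation (O2, visible light, methylene blue, MeOH, low temperature; then Me2S) is a [4+2] addition of singlet oxygen that can only engage the furan 2,5-positions. It should give the aza-Achmatowicz hemiaminal allyl (5S,8R)-4-(benzyloxy)-8-[(tert-butyldimethylsilyl)oxy]-8a-hydroxy-2-methyl-3-oxo-5-(5-phenylpentyl)-3,5,6,7,8,8a-hexahydroquinoline-1(2H)-carboxylate F6. Deallylation with Pd(PPh3)4 and morpholine frees the N–H hemiaminal, which should lose carbon dioxide and water and tautomerise to 24.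

Step 6. O-Acylation of the silyl enol ether may compete with C-acylation, or protodesilylation by adventitious HCl may return the ketone and with it lose the regiochemical definition of the enol.
Fallback (sets out from 10, returns at 13): the furanone oxygen is brought in as a hydroxyl instead of being alkylated. Mukaiyama aldol addition of 10 to (benzyloxy)acetaldehyde (BF3·OEt2, CH2Cl2, −78 °C) should give (3S,6R)-2-[2-(benzyloxy)-1-hydroxyethyl]-6-[(tert-butyldimethylsilyl)oxy]-3-(5-phenylpentyl)cyclohexan-1-one F7. Dess–Martin oxidation should give the 1,3-diketone (3S,6R)-2-[(benzyloxy)acetyl]-6-[(tert-butyldimethylsilyl)oxy]-3-(5-phenylpentyl)cyclohexan-1-one F8, and hydrogenolysis (H2, Pd/C) the hydroxy diketone (3S,6R)-6-[(tert-butyldimethylsilyl)oxy]-2-(hydroxyacetyl)-3-(5-phenylpentyl)cyclohexan-1-one F9. Acid-catalysed cyclodehydration (pyridinium p-toluenesulfonate, toluene, 60 °C), the hydroxyl oxygen adding to the ring carbonyl with loss of water, closes furanone 13.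

Further compounds
F1 | step 5 | (3S)-3-(5-phenylpentyl)cyclohexan-1-one | O=C1C[C@@H](CCCCCc2ccccc2)CCC1
F2 | step 5 | (2R,5S)-2-[(phenylamino)oxy]-5-(5-phenylpentyl)cyclohexan-1-one | O=C1C[C@@H](CCCCCc2ccccc2)CC[C@H]1ONc1ccccc1
F3 | step 5 | (2R,5S)-2-hydroxy-5-(5-phenylpentyl)cyclohexan-1-one | O=C1C[C@@H](CCCCCc2ccccc2)CC[C@H]1O
F4 | step 5 | (2R,5S)-2-[(tert-butyldimethylsilyl)oxy]-5-(5-phenylpentyl)cyclohexan-1-one | O=C1C[C@@H](CCCCCc2ccccc2)CC[C@H]1O[Si](C)(C)C(C)(C)C
F5 | step 11 | allyl N-{1-[(4S,7R)-3-(benzyloxy)-7-[(tert-butyldimethylsilyl)oxy]-4-(5-phenylpentyl)-4,5,6,7-tetrahydro-1-benzofuran-2-yl]ethyl}carbamate | CC(NC(=O)OCC=C)c1oc2c(c1OCc1ccccc1)[C@@H](CCCCCc1ccccc1)CC[C@H]2O[Si](C)(C)C(C)(C)C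
F6 | step 11 | allyl (5S,8R)-4-(benzyloxy)-8-[(tert-butyldimethylsilyl)oxy]-8a-hydroxy-2-methyl-3-oxo-5-(5-phenylpentyl)-3,5,6,7,8,8a-hexahydroquinoline-1(2H)-carboxylate | CC1N(C(=O)OCC=C)C2(O)C(=C(OCc3ccccc3)C1=O)[C@@H](CCCCCc3ccccc3)CC[C@H]2O[Si](C)(C)C(C)(C)C
F7 | step 6 | (3S,6R)-2-[2-(benzyloxy)-1-hydroxyethyl]-6-[(tert-butyldimethylsilyl)oxy]-3-(5-phenylpentyl)cyclohexan-1-one | O=C1C(C(O)COCc2ccccc2)[C@@H](CCCCCc2ccccc2)CC[C@H]1O[Si](C)(C)C(C)(C)C
F8 | step 6 | (3S,6R)-2-[(benzyloxy)acetyl]-6-[(tert-butyldimethylsilyl)oxy]-3-(5-phenylpentyl)cyclohexan-1-one | O=C1C(C(=O)COCc2ccccc2)[C@@H](CCCCCc2ccccc2)CC[C@H]1O[Si](C)(C)C(C)(C)C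
F9 | step 6 | (3S,6R)-6-[(tert-butyldimethylsilyl)oxy]-2-(hydroxyacetyl)-3-(5-phenylpentyl)cyclohexan-1-one | O=C1C(C(=O)CO)[C@@H](CCCCCc2ccccc2)CC[C@H]1O[Si](C)(C)C(C)(C)C
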